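**Strategy.** Everything rests on disconnecting C6–C7 of the cycloheptane ring (dictyol numbering: ring fusion C1/C5, carbinols C6 and C9, side chain C11–C17 on C7). The key step exploits the 1,4-relationship between the C6 hydroxyl and the C12 oxygen across C7–C11: the target is a seco-form of a cis-fused α-methylene-γ-butyrolactone on the trans-hydroazulene. An intramolecular chromium-mediated allylation of a C6 aldehyde by a (Z)-2-(bromomethyl)enoate closes the seven-membered ring, sets C6 and C7 and lactonises; the lactone's convex face then fixes C11, and C12/C13 follow by γ-alkoxyallylboration. The precursor is an open-chain trans-1,2-disubstituted cyclopentene bearing the aldehyde and the allylic bromide arm.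

Key step: step 12

Remark: locants C1–C19 follow the dictyol numbering of the target (C4 is the methyl-bearing ring alkene carbon, C18 the exocyclic methylene on C10, C19 the methyl on C11). The sense of induction of each chiral catalyst or reagent is assigned by the accepted models; its antipode would be used should the sense prove opposite.

Step 1
Reactants: 1 furan-2(5H)-one; 2 2-isopropenyl-4,4,5,5-tetramethyl-1,3,2-dioxaborolane
Product: 3 (4S)-4-(prop-1-en-2-yl)oxolan-2-one
Conditions: [Rh(OH)(cod)]2 (2.5 mol%), (S)-2,2'-bis(diphenylphosphino)-1,1'-binaphthyl (6 mol%), dioxane/H2O 10:1, 50 °C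
Reagents that add atoms: none
Why: Rhodium-catalysed asymmetric conjugate addition (Hayashi–Miyaura reaction) of the alkenylboronate to the butenolide should set the β-stereocentre (future C5) by ligand-controlled face selection.

Step 2
Reactants: 3 (4S)-4-(prop-1-en-2-yl)oxolan-2-one; 4 allyl bromide
Product: 5 (3R,4S)-3-(prop-2-en-1-yl)-4-(prop-1-en-2-yl)oxolan-2-one
Conditions: LiN(iPr)2, THF, −78 °C; then 4, DMPU, −78 to −40 °C
Reagents that add atoms: none
Why: Lactone enolate alkylation should occur anti to the adjacent isopropenyl group (1,2-induction on the five-membered enolate), setting the future C1 trans to C5.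

Step 3
Reactants: 5 (3R,4S)-3-(prop-2-en-1-yl)-4-(prop-1-en-2-yl)oxolan-2-one
Product: 6 (3R,4S)-4-(hydroxymethyl)-5-methyl-3-(prop-2-en-1-yl)hex-5-en-2-one (in equilibrium with its cyclic hemiketal)
Conditions: CH3Li (1.05 equiv), THF, −78 °C; NH4Cl (aq)
Reagents that add atoms: methyllithium, [Li]C
Why: Mono-addition of an organolithium to a γ-lactone at low temperature should stop at the tetrahedral lithium hemiketal and give the methyl ketone on quench, leaving both stereocentres untouched.

Step 4
Reactants: 6 (3R,4S)-4-(hydroxymethyl)-5-methyl-3-(prop-2-en-1-yl)hex-5-en-2-one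
Product: 7 (3R,4S)-5-methyl-3-(prop-2-en-1-yl)-4-[(triethylsilyloxy)methyl]hex-5-en-2-one
Conditions: Et3SiCl, imidazole, DMAP (cat.), CH2Cl2, 0 °C to rt
Reagents that add atoms: chlorotriethylsilane, CC[Si](Cl)(CC)CC
Why: Silyl ether formation should trap the open hydroxy ketone tautomer through its unhindered primary hydroxyl.

Step 5
Reactants: 7 (3R,4S)-5-methyl-3-(prop-2-en-1-yl)-4-[(triethylsilyloxy)methyl]hex-5-en-2-one
Product: 8 1-[(1R,2S)-3-methyl-2-[(triethylsilyloxy)methyl]cyclopent-3-en-1-yl]ethan-1-one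
Conditions: second-generation Grubbs catalyst (3 mol%), CH2Cl2, 40 °C
Reagents that add atoms: none
Why: Ring-closing metathesis of the allyl and isopropenyl groups should form the trisubstituted C3=C4 cyclopentene with loss of ethene, the trans relationship being carried over from 5.

Step 6
Reactants: 8 1-[(1R,2S)-3-methyl-2-[(triethylsilyloxy)methyl]cyclopent-3-en-1-yl]ethan-1-one
Product: 9 1-[(1R,2S)-3-methyl-2-[(triethylsilyloxy)methyl]cyclopent-3-en-1-yl]ethenyl trifluoromethanesulfonate
Conditions: KN(SiMe3)2, THF, −78 °C; then PhNTf2, −78 to 0 °C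
Reagents that add atoms: N-phenylbis(trifluoromethanesulfonimide), FC(F)(F)S(=O)(=O)N(c1ccccc1)S(=O)(=O)C(F)(F)F
Why: Kinetic deprotonation of the methyl ketone at the methyl group and O-triflation of the enolate should give the 1,1-disubstituted enol triflate that becomes C10=C18.

Step 7
Reactants: 9 1-[(1R,2S)-3-methyl-2-[(triethylsilyloxy)methyl]cyclopent-3-en-1-yl]ethenyl trifluoromethanesulfonate
Product: 10 2-[(1R,2S)-3-methyl-2-[(triethylsilyloxy)methyl]cyclopent-3-en-1-yl]prop-2-enal
Conditions: Pd(PPh3)4 (5 mol%), CO (1 atm), Bu3SnH (slow addition), LiCl, THF, 50 °C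
Reagents that add atoms: carbon monoxide, [C-]#[O+]
Why: Palladium-catalysed reductive carbonylation (Stille-type formylation) of the enol triflate should install C9 as the aldehyde of a 2-substituted acrolein, slow hydride addition suppressing direct reduction.

Step 8
Reactants: 10 2-[(1R,2S)-3-methyl-2-[(triethylsilyloxy)methyl]cyclopent-3-en-1-yl]prop-2-enal; 11 2-allyl-4,4,5,5-tetramethyl-1,3,2-dioxaborolane
Product: 12 (3R)-2-[(1R,2S)-3-methyl-2-[(triethylsilyloxy)methyl]cyclopent-3-en-1-yl]hexa-1,5-dien-3-ol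
Conditions: (R)-3,3'-bis(2,4,6-triisopropylphenyl)-1,1'-binaphthyl-2,2'-diyl hydrogenphosphate (5 mol%), toluene, −30 °C
Reagents that add atoms: none
Why: Chiral phosphoric acid-catalysed allylboration through a chair transition state should set C9 (R) under catalyst control, the neutral cold conditions avoiding isomerisation of the α-methylene aldehyde.

Step 9
Reactants: 12 (3R)-2-[(1R,2S)-3-methyl-2-[(triethylsilyloxy)methyl]cyclopent-3-en-1-yl]hexa-1,5-dien-3-ol
Product: 13 tert-butyldimethylsilyl ether of 12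
Conditions: tBuMe2SiOTf, 2,6-lutidine, CH2Cl2, −78 °C
Reagents that add atoms: tert-butyldimethylsilyl trifluoromethanesulfonate, CC(C)(C)[Si](C)(C)OS(=O)(=O)C(F)(F)F
Why: Silylation of the hindered allylic alcohol protects C9–OH until the last step and supplies the bulky α-face group used in the key step.

Step 10
Reactants: 13 tert-butyldimethylsilyl ether of 12; 14 methyl 2-(bromomethyl)prop-2-enoate
Product: 15 methyl (2Z,5R)-2-(bromomethyl)-5-(tert-butyldimethylsilyloxy)-6-[(1R,2S)-3-methyl-2-[(triethylsilyloxy)methyl]cyclopent-3-en-1-yl]hepta-2,6-dienoate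
Conditions: second-generation Hoveyda–Grubbs catalyst (5 mol%), 14 (3 equiv), CH2Cl2, 40 °C
Reagents that add atoms: none
Why: Cross-metathesis of the only monosubstituted alkene with the 1,1-disubstituted acrylate should give the trisubstituted enoate with C8 trans to the ester, i.e. the (Z)-2-(bromomethyl)enoate.

Step 11
Reactants: 15 methyl (2Z,5R)-2-(bromomethyl)-5-(tert-butyldimethylsilyloxy)-6-[(1R,2S)-3-methyl-2-[(triethylsilyloxy)methyl]cyclopent-3-en-1-yl]hepta-2,6-dienoate
Product: 16 methyl (2Z,5R)-2-(bromomethyl)-5-(tert-butyldimethylsilyloxy)-6-[(1R,2S)-2-formyl-3-methylcyclopent-3-en-1-yl]hepta-2,6-dienoate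
Conditions: (COCl)2, DMSO, CH2Cl2, −78 to −40 °C; iPr2NEt, −78 °C; pH 7 buffer
Reagents that add atoms: none
Why: Direct Swern oxidation of a primary triethylsilyl ether (cleaved and oxidised in one flask while the secondary tert-butyldimethylsilyl ether survives) should give the β,γ-unsaturated aldehyde under cold conditions that do not epimerise C5.

Step 12
Reactants: 16 methyl (2Z,5R)-2-(bromomethyl)-5-(tert-butyldimethylsilyloxy)-6-[(1R,2S)-2-formyl-3-methylcyclopent-3-en-1-yl]hepta-2,6-dienoate
Product: 18 (1R,5S,6R,7S,9R)-9-(tert-butyldimethylsilyloxy)-α-methylene 6,12-lactone of the trans-hydroazulene (C11=C19 methylene; C3=C4 and C10=C18 in place), via hydroxy ester 17 (not isolated)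
Conditions: CrCl2 (8 equiv), THF, rt, slow addition of 16 to 2 mM; NH4Cl (aq); PPTS (cat.), CH2Cl2, rt
Reagents that add atoms: none
Why: Two equivalents of CrCl2 insert into the allylic C–Br bond to give a (Z)-configured γ-substituted 2-(methoxycarbonyl)allylchromium species (trivalent chromium), which adds through its γ-carbon C7 to the tethered C6 aldehyde in a six-membered chair (Zimmerman–Traxler) transition state, and the resulting alkoxide acylates on the neighbouring ester. The closest known reaction type is the intramolecular Nozaki–Hiyama–Kishi allylation, in the form of the metal-promoted cyclisation–lactonisation of 2-(bromomethyl)acrylates used to build α-methylene lactones on seven-membered rings. The carbocycle closes in a 7-exo-trig mode (C7 onto the exocyclic C6=O) and the lactone in a 5-exo-trig mode (O6 onto the C12 ester). C7 relative to C6: C8, cis to the CH2–Cr carbon, sits axial in the chair and C5 of the aldehyde equatorial, which gives the syn homoallylic alkoxide, i.e. H6/H7 cis, the arrangement that lactonises to the cis-fused ring. C6 relative to C5: the trans-fused chair-like seven-membered transition state makes C7 approach anti to the C4 vinyl carbon, and the bulky chromium alkoxide should take the equatorial β position, away from H1 and the α-oriented C9 silyloxy group, giving 6R,7S. The step needs ring closure to beat intermolecular coupling (slow addition at high dilution), γ- over α-attack (inherent to allylchromium) and no enolisation of the β,γ-unsaturated aldehyde (the reagent is non-basic and leaves ester, silyl ether and alkenes alone).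

Step 13
Reactants: 18 α-methylene lactone
Product: 19 (1R,5S,6R,7S,9R,11R)-9-(tert-butyldimethylsilyloxy)-11-methyl 6,12-lactone
Conditions: NaBH4, MeOH/THF, 0 °C
Reagents that add atoms: none
Why: Conjugate hydride reduction of the α-methylene lactone, the only conjugated alkene, followed by kinetic protonation of the enolate on the convex face of the cis-fused bicycle should set C11 (R) with the methyl on the concave face.

Step 14
Reactants: 19 11-methyl 6,12-lactone
Product: 20 the corresponding lactol (C12 hemiacetal, anomeric mixture)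
Conditions: iBu2AlH (1.1 equiv), CH2Cl2, −78 °C; Rochelle salt (aq)
Reagents that add atoms: none
Why: Partial reduction of a γ-lactone at low temperature should stop at the lactol, which unmasks C12 as an aldehyde while C6–O stays free of any protecting group.

Step 15
Reactants: 20 lactol; 21 3-(methoxymethoxy)prop-1-ene
Product: 22 (1R,5S,6R,7S,9R,11R,12S,13S)-9-(tert-butyldimethylsilyloxy)-13-(methoxymethoxy)-6,12-diol with a C14=C15 vinyl terminus
Conditions: 21, s-BuLi, THF, −78 °C; (+)-B-methoxydiisopinocampheylborane; BF3·OEt2; then 20, −78 °C to rt; NaOH, H2O2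
Reagents that add atoms: none
Why: Brown γ-alkoxyallylboration of the hydroxy aldehyde tautomer through a chair Zimmerman–Traxler transition state: the (Z)-geometry should give the syn C12/C13 diol derivative and the isopinocampheyl groups control the aldehyde face (C12 S, reagent control over the C11 centre).

Step 16
Reactants: 22 13-(methoxymethoxy)-6,12-diol
Product: 23 (1R,5S,6R,7S,9R,11R,12S,13S)-9-(tert-butyldimethylsilyloxy)-6,12,13-triol (vinyl terminus)
Conditions: ZnBr2, n-PrSH, CH2Cl2, 0 °C
Reagents that add atoms: none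
Why: Lewis acid/thiol cleavage of the methoxymethyl ether should spare the silyl ether and is done before the allylic C13 oxygen becomes ionisable by the trisubstituted alkene.

Step 17
Reactants: 23 6,12,13-triol
Product: 24 12,13-diacetate of 23 (C6–OH free, vinyl terminus)
Conditions: Ac2O (2.5 equiv), pyridine, CH2Cl2, 0 °C to rt
Reagents that add atoms: acetic anhydride, CC(=O)OC(C)=O
Why: Acetylation without an acyl-transfer catalyst should take the two side-chain hydroxyls and leave the C6 hydroxyl, which is flanked by two ring methines and the C4 vinyl methyl.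

Step 18
Reactants: 24 12,13-diacetate (vinyl terminus); 25 2-methylbut-2-ene
Product: 26 9-O-tert-butyldimethylsilyl ether of the target
Conditions: second-generation Grubbs catalyst (5 mol%), 25 (large excess), CH2Cl2, 40 °C
Reagents that add atoms: none
Why: Cross-metathesis of the terminal vinyl group with 2-methylbut-2-ene should install the C15 gem-dimethyl alkene with loss of propene, the 1,1-disubstituted and trisubstituted ring alkenes being too hindered to react.

Step 19
Reactants: 26 9-O-tert-butyldimethylsilyl ether of the target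
Product: 27 target CNP0423623.2, (1R,5S,6R,7S,9R,11R,12S,13S)
Conditions: HF·pyridine, pyridine, THF, 0 °C to rt
Reagents that add atoms: none
Why: Buffered fluoride desilylation should free C9–OH without acetate migration or cleavage.

**Compound list**

1 | furan-2(5H)-one | O=C1OCC=C1 | starting material
2 | 2-isopropenyl-4,4,5,5-tetramethyl-1,3,2-dioxaborolane | C=C(C)B1OC(C)(C)C(C)(C)O1 | starting material
3 | (4S)-4-(prop-1-en-2-yl)oxolan-2-one | O=C1OC[C@@H](C1)C(C)=C | intermediate
4 | allyl bromide | C=CCBr | starting material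
5 | (3R,4S)-3-(prop-2-en-1-yl)-4-(prop-1-en-2-yl)oxolan-2-one | C=CC[C@H]1C(=O)OC[C@@H]1C(C)=C | intermediate
6 | (3R,4S)-4-(hydroxymethyl)-5-methyl-3-(prop-2-en-1-yl)hex-5-en-2-one | C=CC[C@@H](C(C)=O)[C@H](CO)C(C)=C | intermediate
7 | (3R,4S)-5-methyl-3-(prop-2-en-1-yl)-4-[(triethylsilyloxy)methyl]hex-5-en-2-one | C=CC[C@@H](C(C)=O)[C@H](CO[Si](CC)(CC)CC)C(C)=C | intermediate
8 | 1-[(1R,2S)-3-methyl-2-[(triethylsilyloxy)methyl]cyclopent-3-en-1-yl]ethan-1-one | CC[Si](CC)(CC)OC[C@@H]1C(C)=CC[C@H]1C(C)=O | intermediate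
9 | 1-[(1R,2S)-3-methyl-2-[(triethylsilyloxy)methyl]cyclopent-3-en-1-yl]ethenyl trifluoromethanesulfonate | C=C(OS(=O)(=O)C(F)(F)F)[C@@H]1CC=C(C)[C@H]1CO[Si](CC)(CC)CC | intermediate
10 | 2-[(1R,2S)-3-methyl-2-[(triethylsilyloxy)methyl]cyclopent-3-en-1-yl]prop-2-enal | C=C(C=O)[C@@H]1CC=C(C)[C@H]1CO[Si](CC)(CC)CC | intermediate
11 | 2-allyl-4,4,5,5-tetramethyl-1,3,2-dioxaborolane | C=CCB1OC(C)(C)C(C)(C)O1 | starting material
12 | (3R)-2-[(1R,2S)-3-methyl-2-[(triethylsilyloxy)methyl]cyclopent-3-en-1-yl]hexa-1,5-dien-3-ol | C=CC[C@@H](O)C(=C)[C@@H]1CC=C(C)[C@H]1CO[Si](CC)(CC)CC | intermediate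
13 | tert-butyldimethylsilyl ether of 12 | C=CC[C@@H](O[Si](C)(C)C(C)(C)C)C(=C)[C@@H]1CC=C(C)[C@H]1CO[Si](CC)(CC)CC | intermediate
14 | methyl 2-(bromomethyl)prop-2-enoate | C=C(CBr)C(=O)OC | starting material
15 | methyl (2Z,5R)-2-(bromomethyl)-5-(tert-butyldimethylsilyloxy)-6-[(1R,2S)-3-methyl-2-[(triethylsilyloxy)methyl]cyclopent-3-en-1-yl]hepta-2,6-dienoate | COC(=O)/C(CBr)=C/C[C@@H](O[Si](C)(C)C(C)(C)C)C(=C)[C@@H]1CC=C(C)[C@H]1CO[Si](CC)(CC)CC | intermediate
16 | methyl (2Z,5R)-2-(bromomethyl)-5-(tert-butyldimethylsilyloxy)-6-[(1R,2S)-2-formyl-3-methylcyclopent-3-en-1-yl]hepta-2,6-dienoate | COC(=O)/C(CBr)=C/C[C@@H](O[Si](C)(C)C(C)(C)C)C(=C)[C@@H]1CC=C(C)[C@H]1C=O | intermediate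
17 | methyl 2-[(1R,5S,6R,7S,9R)-9-(tert-butyldimethylsilyloxy)-6-hydroxy-hydroazulen-7-yl]prop-2-enoate (hydroxy ester, dictyol numbering) | C=C1[C@H](O[Si](C)(C)C(C)(C)C)C[C@@H](C(=C)C(=O)OC)[C@@H](O)[C@@H]2C(C)=CC[C@@H]12 | intermediate (not isolated)
18 | (1R,5S,6R,7S,9R)-9-(tert-butyldimethylsilyloxy)-α-methylene 6,12-lactone | C=C1[C@H](O[Si](C)(C)C(C)(C)C)C[C@H]3C(=C)C(=O)O[C@H]3[C@@H]2C(C)=CC[C@@H]12 | intermediate
19 | (1R,5S,6R,7S,9R,11R)-9-(tert-butyldimethylsilyloxy)-11-methyl 6,12-lactone | C=C1[C@H](O[Si](C)(C)C(C)(C)C)C[C@H]3[C@@H](C)C(=O)O[C@H]3[C@@H]2C(C)=CC[C@@H]12 | intermediate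
20 | lactol of 19 (C12 hemiacetal) | C=C1[C@H](O[Si](C)(C)C(C)(C)C)C[C@H]3[C@@H](C)C(O)O[C@H]3[C@@H]2C(C)=CC[C@@H]12 | intermediate
21 | 3-(methoxymethoxy)prop-1-ene | C=CCOCOC | starting material
22 | (12S,13S)-13-(methoxymethoxy)-6,12-diol, 9-O-silyl, vinyl terminus | C=C1[C@H](O[Si](C)(C)C(C)(C)C)C[C@@H]([C@@H](C)[C@H](O)[C@H](C=C)OCOC)[C@@H](O)[C@@H]2C(C)=CC[C@@H]12 | intermediate
23 | (12S,13S)-6,12,13-triol, 9-O-silyl, vinyl terminus | C=C1[C@H](O[Si](C)(C)C(C)(C)C)C[C@@H]([C@@H](C)[C@H](O)[C@H](C=C)O)[C@@H](O)[C@@H]2C(C)=CC[C@@H]12 | intermediate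
24 | 12,13-diacetate of 23 | C=C1[C@H](O[Si](C)(C)C(C)(C)C)C[C@@H]([C@@H](C)[C@H](OC(C)=O)[C@H](C=C)OC(C)=O)[C@@H](O)[C@@H]2C(C)=CC[C@@H]12 | intermediate
25 | 2-methylbut-2-ene | CC=C(C)C | starting material
26 | 9-O-tert-butyldimethylsilyl ether of the target | C=C1[C@H](O[Si](C)(C)C(C)(C)C)C[C@@H]([C@@H](C)[C@H](OC(C)=O)[C@H](C=C(C)C)OC(C)=O)[C@@H](O)[C@@H]2C(C)=CC[C@@H]12 | intermediate
27 | CNP0423623.2 | C=C1[C@H](O)C[C@@H]([C@@H](C)[C@H](OC(C)=O)[C@H](C=C(C)C)OC(C)=O)[C@@H](O)[C@@H]2C(C)=CC[C@@H]12 | target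

**Step count.** Total: 19 steps. Longest linear sequence: 19 steps (from 1; all other inputs are commercial).

**Steps most likely to fail**

Step 12 (key step). The closure may suffer from intermolecular coupling of the allylchromium, from addition to the α face of the aldehyde (giving the C6,C7-bis-epimeric cis-lactone) or from epimerisation of the β,γ-unsaturated aldehyde. The fallback replaces the organochromium addition by a radical ketyl–olefin cyclisation and sets out from 13. Cross-metathesis with methyl methacrylate (second-generation Hoveyda–Grubbs catalyst) should give methyl (2E,5R)-5-(tert-butyldimethylsilyloxy)-2-methyl-6-[(1R,2S)-3-methyl-2-[(triethylsilyloxy)methyl]cyclopent-3-en-1-yl]hepta-2,6-dienoate F1. Direct Swern oxidation as in step 11 should give the C6 aldehyde F2. SmI2 and MeOH in THF at −78 °C should generate the C6 ketyl, which adds 7-exo-trig to the enoate β-carbon C7. The cis hydroxy ester lactonises with PPTS, and the route is rejoined at 19. C11, set here by protonation of the samarium enolate, would be corrected if needed by deprotonation with LiN(iPr)2 and kinetic protonation on the convex face.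

Step 15. The allylboration may stall through slow opening of the hindered cis-fused lactol, through protonolysis of the borane by the free hydroxyl, or through mismatched double diastereoselection against C11. The fallback uses an acyclic protected aldehyde and substrate control, and sets out from 19. Me3Al and MeNH(OMe)·HCl should open the lactone to the C6-hydroxy Weinreb amide F3. Et3SiOTf and 2,6-lutidine should give the C6 triethylsilyl ether F4. iBu2AlH at −78 °C should give the C12 aldehyde F5. BF3·OEt2-promoted addition of (Z)-tributyl[3-(methoxymethoxy)prop-2-en-1-yl]stannane at −78 °C proceeds through an open transition state, which gives the syn diol derivative, with Felkin–Anh control from C11; this should give the 6-O-triethylsilyl 13-O-methoxymethyl alcohol F6. PPTS in MeOH followed by ZnBr2/n-PrSH removes both groups, and the route is rejoined at 23.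

Step 10. The cross-metathesis may give poor turnover with the allylic bromide and the 1,1-disubstituted acrylate, with homodimerisation of 13 taking over. The fallback builds the enoate by aldol and Morita–Baylis–Hillman chemistry and sets out from 10. A Mukaiyama aldol with 1-(tert-butylthio)-1-(trimethylsilyloxy)ethene, catalysed by Ti(OiPr)4 and the antipode of 1,1'-bi-2-naphthol that delivers the (3R)-adduct, should give the β-hydroxy thioester F7. tBuMe2SiOTf and 2,6-lutidine should give the silyl ether F8. iBu2AlH at −78 °C should give the C7 aldehyde F9. A Morita–Baylis–Hillman reaction with methyl acrylate and DABCO should give the allylic alcohol F10 (C7 epimers, both usable). N-Bromosuccinimide and Me2S then effect bromination with allylic transposition, and the route is rejoined at 15.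

**Further compounds**

F1 | step 12 | methyl (2E,5R)-5-(tert-butyldimethylsilyloxy)-2-methyl-6-[(1R,2S)-3-methyl-2-[(triethylsilyloxy)methyl]cyclopent-3-en-1-yl]hepta-2,6-dienoate | COC(=O)/C(C)=C/C[C@@H](O[Si](C)(C)C(C)(C)C)C(=C)[C@@H]1CC=C(C)[C@H]1CO[Si](CC)(CC)CC
F2 | step 12 | methyl (2E,5R)-5-(tert-butyldimethylsilyloxy)-6-[(1R,2S)-2-formyl-3-methylcyclopent-3-en-1-yl]-2-methylhepta-2,6-dienoate | COC(=O)/C(C)=C/C[C@@H](O[Si](C)(C)C(C)(C)C)C(=C)[C@@H]1CC=C(C)[C@H]1C=O
F3 | step 15 | C6-hydroxy C12 N-methoxy-N-methylamide from 19 | C=C1[C@H](O[Si](C)(C)C(C)(C)C)C[C@@H]([C@@H](C)C(=O)N(C)OC)[C@@H](O)[C@@H]2C(C)=CC[C@@H]12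
F4 | step 15 | 6-O-triethylsilyl ether of F3 | C=C1[C@H](O[Si](C)(C)C(C)(C)C)C[C@@H]([C@@H](C)C(=O)N(C)OC)[C@@H](O[Si](CC)(CC)CC)[C@@H]2C(C)=CC[C@@H]12
F5 | step 15 | 6-O-triethylsilyl C12 aldehyde | C=C1[C@H](O[Si](C)(C)C(C)(C)C)C[C@@H]([C@@H](C)C=O)[C@@H](O[Si](CC)(CC)CC)[C@@H]2C(C)=CC[C@@H]12
F6 | step 15 | 6-O-triethylsilyl 13-O-methoxymethyl (12S,13S)-12-ol | C=C1[C@H](O[Si](C)(C)C(C)(C)C)C[C@@H]([C@@H](C)[C@H](O)[C@H](C=C)OCOC)[C@@H](O[Si](CC)(CC)CC)[C@@H]2C(C)=CC[C@@H]12
F7 | step 10 | S-tert-butyl (3R)-3-hydroxy-4-[(1R,2S)-3-methyl-2-[(triethylsilyloxy)methyl]cyclopent-3-en-1-yl]pent-4-enethioate | CC(C)(C)SC(=O)C[C@@H](O)C(=C)[C@@H]1CC=C(C)[C@H]1CO[Si](CC)(CC)CC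
F8 | step 10 | tert-butyldimethylsilyl ether of F7 | CC(C)(C)SC(=O)C[C@@H](O[Si](C)(C)C(C)(C)C)C(=C)[C@@H]1CC=C(C)[C@H]1CO[Si](CC)(CC)CC
F9 | step 10 | (3R)-3-(tert-butyldimethylsilyloxy)-4-[(1R,2S)-3-methyl-2-[(triethylsilyloxy)methyl]cyclopent-3-en-1-yl]pent-4-enal | O=CC[C@@H](O[Si](C)(C)C(C)(C)C)C(=C)[C@@H]1CC=C(C)[C@H]1CO[Si](CC)(CC)CC
F10 | step 10 | methyl (5R)-5-(tert-butyldimethylsilyloxy)-3-hydroxy-2-methylidene-6-[(1R,2S)-3-methyl-2-[(triethylsilyloxy)methyl]cyclopent-3-en-1-yl]hept-6-enoate | COC(=O)C(=C)C(O)C[C@@H](O[Si](C)(C)C(C)(C)C)C(=C)[C@@H]1CC=C(C)[C@H]1CO[Si](CC)(CC)CC
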